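Both flavan units share the 7-hydroxy ring A, pyrogallol ring B and 2,3-trans configuration, so one protected (2R,3R)-dihydroflavonol serves twice. Everything rests on disconnecting its pyran ring C at the aryl ether bond O1–C8a. Because C8a lies ortho to C4a, a C4 ketone makes C8a electrophilic: an acyclic anti-aldol ketone with a 2-fluoro-4-benzyloxyphenyl ring A closes ring C by intramolecular SNAr of the C2 alkoxide, both stereocentres already in place. The C4 carbonyl then becomes the C4 cation of the upper unit, which is joined to C2' of ring B of a second dihydroflavonol, and finally the 4-hydroxyl of the lower unit.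

Key step: step 5

Remark: flavan numbering is used for both units (O1, C2, C3, C4, C4a, C5–C8, C8a; ring A = benzo ring, ring B = 2-aryl ring, ring C = pyran ring); compounds 1, 2, 6 and 8 are taken as commercial; the (S)-diamine of step 3 is assumed to direct the addition to the aldehyde face that gives the (2R,3R) adduct, by analogy with simple aromatic aldehydes.

Step 1
Reactants: 1 2-(benzyloxy)acetyl chloride; 2 ethanethiol
Product: 3 S-ethyl 2-(benzyloxy)ethanethioate
Conditions: pyridine, CH2Cl2, 0 °C to rt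
Reagents that add atoms: none
Why: Nucleophilic acyl substitution (thioesterification of an acid chloride by a thiol, pyridine as acid scavenger) should proceed cleanly, and no stereocentre is involved.

Step 2
Reactants: 3 S-ethyl 2-(benzyloxy)ethanethioate
Product: 5 (Z)-{[2-(benzyloxy)-1-(ethylsulfanyl)ethenyl]oxy}trimethylsilane, via lithium enolate 4 (not isolated)
Conditions: LiN(iPr)2, THF, −78 °C; then Me3SiCl, −78 °C to rt; distillation
Reagents that add atoms: chlorotrimethylsilane, C[Si](C)(C)Cl; lithium diisopropylamide, [Li+].CC(C)[N-]C(C)C (lithium, held only by intermediate 4)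
Why: Kinetic deprotonation of the thioester and O-silylation of the enolate (enol silylation) should give mainly the (Z)-ketene silyl thioacetal, with ethylsulfanyl and benzyloxy cis, which is the donor geometry needed for the anti-selective Mukaiyama aldol addition.

Step 3
Reactants: 5 (Z)-{[2-(benzyloxy)-1-(ethylsulfanyl)ethenyl]oxy}trimethylsilane; 6 3,4,5-tris(benzyloxy)benzaldehyde
Product: 7 S-ethyl (2R,3R)-2-(benzyloxy)-3-hydroxy-3-[3,4,5-tris(benzyloxy)phenyl]propanethioate
Conditions: Sn(OTf)2, (S)-1-ethyl-2-(piperidin-1-ylmethyl)pyrrolidine, nBu2Sn(OAc)2, CH2Cl2, −78 °C; then aq. NaHCO3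
Reagents that add atoms: none
Why: In this asymmetric Mukaiyama aldol addition the aldehyde bound to the diamine complex of divalent tin should be attacked on one face by the α-benzyloxy (Z)-donor through an open transition state, which sets C3 (R, the future flavan C2) by reagent control and C2 (R, the future flavan C3) in the anti relationship typical of α-benzyloxy donors.

Step 4
Reactants: 7 S-ethyl (2R,3R)-2-(benzyloxy)-3-hydroxy-3-[3,4,5-tris(benzyloxy)phenyl]propanethioate; 8 [4-(benzyloxy)-2-fluorophenyl]boronic acid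
Product: 9 (2R,3R)-2-(benzyloxy)-1-[4-(benzyloxy)-2-fluorophenyl]-3-hydroxy-3-[3,4,5-tris(benzyloxy)phenyl]propan-1-one
Conditions: Pd2(dba)3 (cat.), tri(2-furyl)phosphine, copper thiophene-2-carboxylate Cu(O2CC4H3S), THF, 50 °C
Reagents that add atoms: none
Why: In this Liebeskind–Srogl ketone synthesis zerovalent palladium inserts into the acyl–sulfur bond and the monovalent copper carboxylate mediates base-free transmetalation from boron, so the β-hydroxyl, the epimerisable α-centre and the aryl fluoride should stay untouched.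

Step 5
Reactants: 9 (2R,3R)-2-(benzyloxy)-1-[4-(benzyloxy)-2-fluorophenyl]-3-hydroxy-3-[3,4,5-tris(benzyloxy)phenyl]propan-1-one
Product: 10 (2R,3R)-3,7-bis(benzyloxy)-2-[3,4,5-tris(benzyloxy)phenyl]-2,3-dihydro-4H-chromen-4-one
Conditions: Cs2CO3, DMF, 0 °C to rt
Reagents that add atoms: none
Why: Intramolecular nucleophilic aromatic substitution (addition–elimination): the caesium alkoxide of the C2 hydroxyl adds to C8a, the fluorine-bearing carbon ortho to the C4 ketone, giving a Meisenheimer anion delocalised through C4a into that carbonyl, and loss of fluoride forms the O1–C8a aryl ether. The closest known reaction type is the base-mediated cyclisation of ortho-fluoroaryl ketones carrying a tethered oxygen nucleophile to chromones and chroman-4-ones. Ring C closes as a six-membered ring fused to ring A, formally 6-endo-trig because both carbons of the attacked C4a=C8a arene bond lie in the new ring, a mode that is allowed and unstrained here. No stereocentre is created; C2 and C3 are carried through with retention because no bond to either carbon is broken, so the anti aldol relationship becomes the 2,3-trans arrangement. The step needs cyclisation to outrun retro-aldol cleavage and enolisation at C3; this should be secured by the ortho-acyl activation (weak base, room temperature or below), by the benzyl ether on the C3 oxygen (the C2 alkoxide is the only nucleophile) and by the diequatorial 2,3-trans product being the preferred epimer.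

Step 6
Reactants: 10 (2R,3R)-3,7-bis(benzyloxy)-2-[3,4,5-tris(benzyloxy)phenyl]-2,3-dihydro-4H-chromen-4-one
Product: 11 (2R,3R)-3,7-dihydroxy-2-(3,4,5-trihydroxyphenyl)-2,3-dihydro-4H-chromen-4-one (dihydrorobinetin)
Conditions: H2 (1 atm), Pd(OH)2/C, THF/MeOH, rt
Reagents that add atoms: none
Why: Heterogeneous hydrogenolysis of the four aryl benzyl ethers and the secondary C3 benzyl ether under neutral conditions should leave the aryl ketone and both stereocentres unchanged.

Step 7
Reactants: 11 (2R,3R)-dihydrorobinetin (about one fifth of the batch)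
Product: 12 (2R,3S,4R)-2-(3,4,5-trihydroxyphenyl)-3,4-dihydro-2H-chromene-3,4,7-triol (leucorobinetinidin)
Conditions: NaBH4, EtOH, N2, 0 °C to rt; AcOH to pH 6; used at once
Reagents that add atoms: none
Why: Borohydride reduction of the C4 ketone of a 2,3-trans-dihydroflavonol by axial hydride delivery should give mainly the 3,4-trans alcohol (4R), a configuration that is lost again in step 8 and so is not critical.

Step 8
Reactants: 12 leucorobinetinidin (added slowly); 11 (2R,3R)-dihydrorobinetin (4 equiv, excess recovered)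
Product: 14 (2R,3R)-2-{2-[(2R,3S,4S)-3,7-dihydroxy-2-(3,4,5-trihydroxyphenyl)-3,4-dihydro-2H-chromen-4-yl]-3,4,5-trihydroxyphenyl}-3,7-dihydroxy-2,3-dihydro-4H-chromen-4-one, via C4 carbocation 13 (not isolated)
Conditions: 0.1 M aq. HCl/EtOH, rt, N2; Sephadex LH-20 (EtOH)
Reagents that add atoms: none
Why: In this acid-catalysed flavan-3,4-diol condensation (Friedel–Crafts alkylation) loss of water from the benzylic C4 position gives cation 13, stabilised by the para C7 hydroxyl of ring A, which should be captured by C2' of the pyrogallol ring B of 11 (ring A of 11 is deactivated by its C4 carbonyl) on the face anti to the C3 hydroxyl, giving the 3,4-trans (4S) linkage.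

Step 9
Reactants: 14 the (4→2')-linked flavan–dihydroflavonol
Product: 15 (2R,3S,4R)-2-{2-[(2R,3S,4S)-3,7-dihydroxy-2-(3,4,5-trihydroxyphenyl)-3,4-dihydro-2H-chromen-4-yl]-3,4,5-trihydroxyphenyl}-3,4-dihydro-2H-chromene-3,4,7-triol
Conditions: NaBH4, EtOH/H2O, N2, 0 °C to rt; AcOH to pH 6; Sephadex LH-20
Reagents that add atoms: none
Why: Borohydride reduction of the remaining C4 ketone, again by axial hydride delivery to a 2,3-trans-dihydroflavonol unit, should set the last stereocentre as 4R (3,4-trans) and complete the flavan-3,4-diol lower unit.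

Compound list
1 | 2-(benzyloxy)acetyl chloride | O=C(Cl)COCc1ccccc1 | starting material
2 | ethanethiol | CCS | starting material
3 | S-ethyl 2-(benzyloxy)ethanethioate | CCSC(=O)COCc1ccccc1 | intermediate
4 | lithium (Z)-2-(benzyloxy)-1-(ethylsulfanyl)ethen-1-olate (not isolated) | [Li+].CCS/C([O-])=C\OCc1ccccc1 | intermediate
5 | (Z)-{[2-(benzyloxy)-1-(ethylsulfanyl)ethenyl]oxy}trimethylsilane | CCS/C(O[Si](C)(C)C)=C\OCc1ccccc1 | intermediate
6 | 3,4,5-tris(benzyloxy)benzaldehyde | O=Cc1cc(OCc2ccccc2)c(OCc2ccccc2)c(OCc2ccccc2)c1 | starting material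
7 | S-ethyl (2R,3R)-2-(benzyloxy)-3-hydroxy-3-[3,4,5-tris(benzyloxy)phenyl]propanethioate | CCSC(=O)[C@H](OCc1ccccc1)[C@H](O)c1cc(OCc2ccccc2)c(OCc2ccccc2)c(OCc2ccccc2)c1 | intermediate
8 | [4-(benzyloxy)-2-fluorophenyl]boronic acid | OB(O)c1ccc(OCc2ccccc2)cc1F | starting material
9 | (2R,3R)-2-(benzyloxy)-1-[4-(benzyloxy)-2-fluorophenyl]-3-hydroxy-3-[3,4,5-tris(benzyloxy)phenyl]propan-1-one | O=C(c1ccc(OCc2ccccc2)cc1F)[C@H](OCc1ccccc1)[C@H](O)c1cc(OCc2ccccc2)c(OCc2ccccc2)c(OCc2ccccc2)c1 | intermediate
10 | (2R,3R)-3,7-bis(benzyloxy)-2-[3,4,5-tris(benzyloxy)phenyl]-2,3-dihydro-4H-chromen-4-one | O=C1c2ccc(OCc3ccccc3)cc2O[C@H](c2cc(OCc3ccccc3)c(OCc3ccccc3)c(OCc3ccccc3)c2)[C@H]1OCc1ccccc1 | intermediate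
11 | (2R,3R)-3,7-dihydroxy-2-(3,4,5-trihydroxyphenyl)-2,3-dihydro-4H-chromen-4-one (dihydrorobinetin) | O=C1c2ccc(O)cc2O[C@H](c2cc(O)c(O)c(O)c2)[C@H]1O | intermediate
12 | (2R,3S,4R)-2-(3,4,5-trihydroxyphenyl)-3,4-dihydro-2H-chromene-3,4,7-triol (leucorobinetinidin) | Oc1ccc2c(c1)O[C@H](c1cc(O)c(O)c(O)c1)[C@@H](O)[C@@H]2O | intermediate
13 | (2R,3S)-3,7-dihydroxy-2-(3,4,5-trihydroxyphenyl)-3,4-dihydro-2H-chromen-4-ylium, the C4 carbocation (not isolated) | Oc1ccc2c(c1)O[C@H](c1cc(O)c(O)c(O)c1)[C@@H](O)[CH+]2 | intermediate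
14 | (2R,3R)-2-{2-[(2R,3S,4S)-3,7-dihydroxy-2-(3,4,5-trihydroxyphenyl)-3,4-dihydro-2H-chromen-4-yl]-3,4,5-trihydroxyphenyl}-3,7-dihydroxy-2,3-dihydro-4H-chromen-4-one | Oc1ccc2c(c1)O[C@H](c1cc(O)c(O)c(O)c1)[C@@H](O)[C@@H]2c1c([C@H]2Oc3cc(O)ccc3C(=O)[C@@H]2O)cc(O)c(O)c1O | intermediate
15 | (2R,3S,4R)-2-{2-[(2R,3S,4S)-3,7-dihydroxy-2-(3,4,5-trihydroxyphenyl)-3,4-dihydro-2H-chromen-4-yl]-3,4,5-trihydroxyphenyl}-3,4-dihydro-2H-chromene-3,4,7-triol | Oc1ccc2c(c1)O[C@H](c1cc(O)c(O)c(O)c1)[C@@H](O)[C@@H]2c1c([C@H]2Oc3cc(O)ccc3[C@@H](O)[C@@H]2O)cc(O)c(O)c1O | target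

Total step count: 9. Longest linear sequence: 9 steps (1 to 15; compound 11 enters both step 7 and step 8).

Steps most likely to fail

Step 5. The β-alkoxide may undergo retro-aldol cleavage or the C3 centre may epimerise faster than fluoride is displaced, eroding yield and optical purity. The fallback removes the carbonyl before ring closure and sets out from 9. Reduction with NaBH4 in THF/MeOH should give (1RS,2R,3R)-2-(benzyloxy)-1-[4-(benzyloxy)-2-fluorophenyl]-3-[3,4,5-tris(benzyloxy)phenyl]propane-1,3-diol F1, in which retro-aldol cleavage is impossible. Its benzylic alkoxide on the carbon bearing ring B (KOtBu, DMSO, 70 °C) should then displace the non-activated fluoride, the other alkoxide being able to form only a four-membered ring. This gives (2R,3S,4RS)-3,7-bis(benzyloxy)-2-[3,4,5-tris(benzyloxy)phenyl]-3,4-dihydro-2H-chromen-4-ol F2. Oxidation of the C4 alcohol with Dess–Martin periodinane comes back to the route at 10.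

Step 8. The cation may be consumed by self-condensation of the free-phenolic electrophile through its own rings A and B, by attack on both faces, or by further alkylation of the product. The fallback differentiates the partners by protection and sets out from 10. Reduction with NaBH4 should give (2R,3S,4R)-3,7-bis(benzyloxy)-2-[3,4,5-tris(benzyloxy)phenyl]-3,4-dihydro-2H-chromen-4-ol F3, whose benzylated rings are weaker nucleophiles than the free pyrogallol ring of 11. Ionisation with BF3·OEt2 in 1,4-dioxane in the presence of excess free 11 should give (2R,3R)-2-{2-[(2R,3S,4S)-3,7-bis(benzyloxy)-2-[3,4,5-tris(benzyloxy)phenyl]-3,4-dihydro-2H-chromen-4-yl]-3,4,5-trihydroxyphenyl}-3,7-dihydroxy-2,3-dihydro-4H-chromen-4-one F4. Hydrogenolysis (H2, Pd(OH)2/C, THF/MeOH) comes back to the route at 14.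

Step 4. Transmetalation from the ortho-fluoro boronic acid to the hindered α-branched acylpalladium species may be slower than protodeboronation, or the free β-hydroxyl may interfere, so that conversion stalls. The fallback replaces the catalytic acyl cross-coupling by polar addition to a Weinreb amide and sets out from 7. Aminolysis with N,O-dimethylhydroxylamine hydrochloride and iPrMgCl (THF, −20 °C) should give (2R,3R)-2-(benzyloxy)-3-hydroxy-N-methoxy-N-methyl-3-[3,4,5-tris(benzyloxy)phenyl]propanamide F5. Bromine–lithium exchange of commercial 4-(benzyloxy)-1-bromo-2-fluorobenzene with nBuLi (THF, −78 °C) should give [4-(benzyloxy)-2-fluorophenyl]lithium F6, which is kept at −78 °C so that it does not lose LiF to an aryne. Addition of F5 to three equivalents of F6 (the first deprotonates the hydroxyl) gives a chelated tetrahedral adduct that resists over-addition. Quenching with aq. NH4Cl at −78 °C comes back to the route at 9.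

Further compounds
F1 | step 5 | (1RS,2R,3R)-2-(benzyloxy)-1-[4-(benzyloxy)-2-fluorophenyl]-3-[3,4,5-tris(benzyloxy)phenyl]propane-1,3-diol | OC(c1ccc(OCc2ccccc2)cc1F)[C@H](OCc1ccccc1)[C@H](O)c1cc(OCc2ccccc2)c(OCc2ccccc2)c(OCc2ccccc2)c1
F2 | step 5 | (2R,3S,4RS)-3,7-bis(benzyloxy)-2-[3,4,5-tris(benzyloxy)phenyl]-3,4-dihydro-2H-chromen-4-ol | OC1c2ccc(OCc3ccccc3)cc2O[C@H](c2cc(OCc3ccccc3)c(OCc3ccccc3)c(OCc3ccccc3)c2)[C@H]1OCc1ccccc1
F3 | step 8 | (2R,3S,4R)-3,7-bis(benzyloxy)-2-[3,4,5-tris(benzyloxy)phenyl]-3,4-dihydro-2H-chromen-4-ol | O[C@@H]1c2ccc(OCc3ccccc3)cc2O[C@H](c2cc(OCc3ccccc3)c(OCc3ccccc3)c(OCc3ccccc3)c2)[C@H]1OCc1ccccc1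
F4 | step 8 | (2R,3R)-2-{2-[(2R,3S,4S)-3,7-bis(benzyloxy)-2-[3,4,5-tris(benzyloxy)phenyl]-3,4-dihydro-2H-chromen-4-yl]-3,4,5-trihydroxyphenyl}-3,7-dihydroxy-2,3-dihydro-4H-chromen-4-one | c1ccccc1COc1ccc2c(c1)O[C@H](c1cc(OCc3ccccc3)c(OCc3ccccc3)c(OCc3ccccc3)c1)[C@@H](OCc1ccccc1)[C@@H]2c1c([C@H]2Oc3cc(O)ccc3C(=O)[C@@H]2O)cc(O)c(O)c1O
F5 | step 4 | (2R,3R)-2-(benzyloxy)-3-hydroxy-N-methoxy-N-methyl-3-[3,4,5-tris(benzyloxy)phenyl]propanamide | CON(C)C(=O)[C@H](OCc1ccccc1)[C@H](O)c1cc(OCc2ccccc2)c(OCc2ccccc2)c(OCc2ccccc2)c1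
F6 | step 4 | [4-(benzyloxy)-2-fluorophenyl]lithium | [Li]c1ccc(OCc2ccccc2)cc1F
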